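The readings stem from a simulated flask on assumed constants; scatter was added.

Count the spare reagent.

| setting | ash | noon | winter | spring |
|---|---|---|---|---|
| substrate | 0.12 M | 0.12 M | 0.12 M | 0.12 M |
| reagent | 0.44 M | 0.300 M | 0.240 M | 0.360 M |
| remark | run made earlier |  |  |  |
| time |  | 2.0 h | 2.0 h | 2.0 h |

ash run (percent of the substrate charged)

| time / min | bis adduct / % | mono adduct / % | substrate / % |
|---|---|---|---|
| 4.00 | 79.1 | 3.3 | 1.0 |
| 12.0 | 74.5 | 0 | 0 |
| 20.0 | 66.0 | 0 | 0 |
| 30.0 | 57.8 | 0 | 0.2 |
| 50.0 | 45.2 | 0 | 0 |
| 60.0 | 40.1 | 0.1 | 0.1 |

(readings scatter by 0.3 percentage points)

- in percentages every species weighs as the substrate in it: one homo dimer counts as two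
- the analysis behind the earlier runs scatters by 0.3 percentage points, standard deviation
- reactions considered so far: reagent + bis adduct -> triple product; 2 substrate -> homo dimer; substrate + reagent -> mono adduct; mono adduct <-> isomer of the product; reagent + mono adduct -> over-reaction product; reagent + mono adduct -> bis adduct

- which of these holds the largest part of the substrate at the end of noon (mono adduct / bis adduct / substrate / triple product)
- which of these holds the largest part of the substrate at the end of winter (mono adduct / bis adduct / substrate / triple product)
- which of these holds the largest part of the substrate at the end of spring (mono adduct / bis adduct / substrate / triple product)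
- final bis adduct in winter, as a percentage of the substrate charged

Substrate takes reagent to mono adduct, which takes a second reagent to bis adduct or over-reaction product; substrate may instead pair to homo dimer, and bis adduct takes a third reagent to triple product. In ash, substrate reads 0 % and mono adduct 0 % at 12.0 min. Bis adduct then reads a fall of 0.0129 /min, which, run back to the start, reads a first-stage yield of 87.0 %, so side routes took about 13.0 %. With about 0.179 M of free reagent, the step to triple product reads 0.00120 /M/s.

Winter's 1.54 h is the minority-partner half-life, a pseudo-first-order clock: the natural logarithm of two over the rate constant times the partner in excess, here bis adduct. By this clock, 59.4 % of the spare reagent, the reagent left once the first stage is over, is used in 2.0 h.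

Two extremes frame winter. If the side routes gave over-reaction product throughout, every substrate took two reagent, spare reagent is 0 M, and bis adduct stays at 87.0 %. If they gave homo dimer throughout, 0.0313 M is spared and bis adduct ends at 71.5 %. Homo dimer competes with reagent for substrate, and winter holds less reagent than ash, so this reckoning commits to the lower end.

Bis adduct and triple product cross at 43.5 %. At the midpoint of the extremes, the same clock, with bis adduct held at its first-stage yield, gives noon an upper figure of 37.4 % triple product, less than the crossing. In spring, on that midpoint, reagent is reckoned at 0.0834 M at the crossing and above that before it, so bis adduct, now the minority partner, has a half-life of at most 1.92 h, shorter than the 2.0 h, and one half-life reaches the crossing.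

The forecast, for which “the reagent left over decides the rest”, names bis adduct for noon, bis adduct for winter, triple product for spring, and 71 % for winter's bis adduct.

Winter ends at 72.2 % bis adduct; noon is led by bis adduct, spring by triple product.

    reagent + bis adduct → triple product (k = 0.00125 /M/s)
    2 substrate → homo dimer (k = 0.00998 /M/s)
    substrate + reagent → mono adduct (k = 0.0701 /M/s)
    mono adduct ⇌ isomer of the product (K = 0.416, k = 1.67 × 10⁻⁴ /s)
    reagent + mono adduct → over-reaction product (k = 0.00632 /M/s)
    reagent + mono adduct → bis adduct (k = 0.0714 /M/s)

Winter ends with 8.66 % homo dimer, which spares 0.0208 M of reagent; the clock of 1.54 h reckons 59.4 % of it into 10.3 % of triple product, and winter holds 11.2 %. In a neighbour of winter with 0.030 M of substrate, spare reagent is reckoned at 0.180 M, more than the bis adduct, so bis adduct is the minority partner, with a clock of 0.892 h. Over 2.24 half-lives, the first-stage yield of 87.0 % read in ash thins to 18.4 %; that neighbour ends with 20.5 % bis adduct.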